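## Retrosynthetic overview

1. Feature: C2 of ring C carries O1 and the donor-rich ring B and lies β to the C4 carbonyl. Moving its C3 bond onto the C4 oxygen gives an isomeric enol acetal, a 2-aryl-4-methylene-4H-1,3-benzodioxine, in which ring A is a salicylate and C2 is an aldehyde carbon.
2. Disconnection 1 (C2–C3, closes ring C, sets C2): catalytic enantioselective Petasis–Ferrier rearrangement. The racemic acetal ionises to a planar C2 oxocarbenium ion paired with a chiral imidodiphosphorimidate anion.
3. Disconnection 2: C4=CH2 (the future C3) comes from lactone methylenation. The 1,3-benzodioxin-4-one (O1–C2 and O3–C2) comes from persilylated 2,4,6-trihydroxybenzoic acid and the ring B aldehyde.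
4. Disconnection 3: C5'–C1'' comes from geranyl bromide and the aryllithium of acetal-masked 5-bromo-2-silyloxy-4-methoxybenzaldehyde.
5. Ring order: rings A and B are bought, the sacrificial dioxinone ring is closed first, and ring C is made from it in the key step. The three silyl ethers are removed last with buffered HF.

Key step: step 8

Conventions: flavanone numbering is used (O1, C2, C3, C4, C4a–C8a; ring B primed; geranyl double-primed). In the benzodioxines O1 and C2 keep their numbers, and O3 is the oxygen that becomes the C4 carbonyl oxygen. TBS = tert-butyldimethylsilyl, TMS = trimethylsilyl, geranyl = (2E)-3,7-dimethylocta-2,6-dien-1-yl. IDPi = 3,3'-diaryl-BINOL-derived imidodiphosphorimidate acid, (ArO)2P(=NTf)–NH–P(=NTf)(OAr)2.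

Assumption: which IDPi enantiomer delivers (2S) cannot be derived for this new substrate class. It is fixed in a test run, and the route is written for that enantiomer.

## Route

Step 1
Reactants: 1 5-bromo-2-hydroxy-4-methoxybenzaldehyde
Product: 2 5-bromo-2-(tert-butyldimethylsilyloxy)-4-methoxybenzaldehyde
Conditions: TBSCl, imidazole, DMF, 0 °C to rt
Reagents that add atoms: tert-butyldimethylsilyl chloride, CC(C)(C)[Si](C)(C)Cl
Why: Imidazole-promoted O-silylation of a phenol, which also works on the chelated salicylaldehyde OH in DMF and removes the acidic proton before the organolithium step.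

Step 2
Reactants: 2 5-bromo-2-(tert-butyldimethylsilyloxy)-4-methoxybenzaldehyde
Product: 3 5-bromo-2-(tert-butyldimethylsilyloxy)-4-methoxybenzaldehyde dimethyl acetal
Conditions: HC(OMe)3, PPTS (cat.), MeOH, rt; Et3N quench
Reagents that add atoms: trimethyl orthoformate, COC(OC)OC
Why: Acid-catalysed acetalisation with an orthoester as water scavenger masks the aldehyde, which n-BuLi and the aryllithium of step 3 would otherwise attack, and the aryl TBS ether tolerates PPTS in methanol.

Step 3
Reactants: 3 5-bromo-2-(tert-butyldimethylsilyloxy)-4-methoxybenzaldehyde dimethyl acetal; 4 geranyl bromide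
Product: 7 2-(tert-butyldimethylsilyloxy)-5-geranyl-4-methoxybenzaldehyde, via aryllithium 5 (not isolated), via geranylated dimethyl acetal 6 (not isolated)
Conditions: n-BuLi, THF, −78 °C; CuBr·SMe2 (10 mol %), 4, −78 to 0 °C; then 10% aq. citric acid, THF, rt
Reagents that add atoms: water, O
Why: Bromine–lithium exchange outruns attack on acetal or silyl ether at −78 °C (no silyloxy group ortho to lithium, so no retro-Brook shift), the copper-catalysed allylic substitution takes place at the unhindered primary carbon with the E olefin retained, and the donor-rich acetal hydrolyses under citric acid that leaves the aryl TBS ether and the trisubstituted olefins alone.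

Step 4
Reactants: 8 2,4,6-trihydroxybenzoic acid
Product: 9 trimethylsilyl 2,4,6-tris(trimethylsilyloxy)benzoate
Conditions: HMDS, TMSCl (cat.), CH2Cl2, rt to 40 °C; evaporation, used crude
Reagents that add atoms: hexamethyldisilazane, C[Si](C)(C)N[Si](C)(C)C
Why: Exhaustive silylation with HMDS is neutral and gives only ammonia, so an acid that loses CO2 readily under protic acid or on heating becomes a soluble, anhydrous bis-nucleophile (silyl ester plus ortho silyl ether) for silyl-transfer acetalisation.

Step 5
Reactants: 7 2-(tert-butyldimethylsilyloxy)-5-geranyl-4-methoxybenzaldehyde; 9 trimethylsilyl 2,4,6-tris(trimethylsilyloxy)benzoate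
Product: 11 rac-2-[2-(tert-butyldimethylsilyloxy)-5-geranyl-4-methoxyphenyl]-5,7-dihydroxy-4H-1,3-benzodioxin-4-one, via bis-TMS benzodioxinone 10 (not isolated)
Conditions: TMSOTf (20 mol %), CH2Cl2, −78 °C; pyridine; then pH 7 phosphate buffer, THF, 0 °C to rt
Reagents that add atoms: none
Why: Noyori-type silyl-transfer acetalisation, the usual entry to dioxanones for Petasis–Ferrier sequences: the silyl ester and one of the two equivalent ortho OTMS groups add to the TMSOTf-activated aldehyde with irreversible loss of (Me3Si)2O at −78 °C, where the geranyl chain and aryl TBS ether are safe, the two labile aryl TMS ethers fall off in the buffered work-up, and C2 forms racemic, which is harmless because step 8 erases it.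

Step 6
Reactants: 11 rac-2-[2-(tert-butyldimethylsilyloxy)-5-geranyl-4-methoxyphenyl]-5,7-dihydroxy-4H-1,3-benzodioxin-4-one
Product: 12 rac-5,7-bis(tert-butyldimethylsilyloxy)-2-[2-(tert-butyldimethylsilyloxy)-5-geranyl-4-methoxyphenyl]-4H-1,3-benzodioxin-4-one
Conditions: TBSCl (excess), imidazole, DMF, 0 °C to rt
Reagents that add atoms: tert-butyldimethylsilyl chloride, CC(C)(C)[Si](C)(C)Cl
Why: Imidazole-mediated phenol silylation, in which the 5-OH is chelated only to a lactone carbonyl (as in a salicylate ester) and follows the 7-OH with excess reagent, while the absence of a silyl triflate avoids ionising the acylal.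

Step 7
Reactants: 12 rac-5,7-bis(tert-butyldimethylsilyloxy)-2-[2-(tert-butyldimethylsilyloxy)-5-geranyl-4-methoxyphenyl]-4H-1,3-benzodioxin-4-one
Product: 13 rac-5,7-bis(tert-butyldimethylsilyloxy)-2-[2-(tert-butyldimethylsilyloxy)-5-geranyl-4-methoxyphenyl]-4-methylene-4H-1,3-benzodioxine
Conditions: Cp2TiMe2, toluene, 65–70 °C, dark; pentane, filtration through basic alumina (1% Et3N)
Reagents that add atoms: dimethyltitanocene Cp2TiMe2, C[Ti+2]C.[CH-]1C=CC=C1.[CH-]1C=CC=C1
Why: Petasis methylenation, in which thermally formed Cp2Ti=CH2 turns the lactone carbonyl of a dioxanone into the exocyclic enol ether (the new CH2 is the future C3) under neutral, non-Lewis-acidic conditions that spare silyl ethers, the acetal and trisubstituted olefins, and the acid-labile product is handled only on base-washed supports.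

Step 8
Reactants: 13 rac-5,7-bis(tert-butyldimethylsilyloxy)-2-[2-(tert-butyldimethylsilyloxy)-5-geranyl-4-methoxyphenyl]-4-methylene-4H-1,3-benzodioxine
Product: 15 (2S)-5,7-bis(tert-butyldimethylsilyloxy)-2-[2-(tert-butyldimethylsilyloxy)-5-geranyl-4-methoxyphenyl]chroman-4-one, via ring-opened oxocarbenium enol silane 14 (not isolated)
Conditions: IDPi (5 mol %) premixed with allyltrimethylsilane (6 mol %) at rt, toluene (0.02 M), −78 °C; Et3N quench at −78 °C
Reagents that add atoms: none
Why: Proposed new method: the silylated catalyst (Me3Si+ paired with the chiral IDPi anion, made from the IDPi acid and allyltrimethylsilane because the isomerisation itself brings in no silicon reagent) silylates the enol-ether oxygen O3, the C2–O3 bond ionises, and 14 results, in which a C2=O1+ oxocarbenium ion conjugated with the 2'-silyloxy-4'-methoxyphenyl ring faces the ring A α-silyloxystyrene, whose CH2 terminus (the future C3) attacks C2 before the silyl group on the new C4 carbonyl passes to the next molecule of 13, so that silicon stays catalytic. The closest known reactions are the racemic Petasis–Ferrier rearrangement of 4-methylene-1,3-dioxanes with Me2AlCl and the silylium/IDPi-catalysed enantioselective additions of enol silanes to oxocarbenium ions, and what is new is their merger and its use on a benzodioxine. Ring C closes in the 6-(enolendo)-endo-trig mode (C3=C4 and C2=O1+ both end up inside the six-membered ring), which is geometrically allowed and is helped by the two ortho substituents that twist the enol silane out of the ring A plane toward C2. C2 is the only new stereocentre and is under catalyst control: ionisation erases the acetal configuration, both enantiomers of 13 give the same planar cation, and the confined anion shields one face so that the (2S) ketone should form. The step needs C- rather than O-recombination and C2–O3 rather than C2–O1 cleavage, and reversibility secures both, since O-recombination or opening at O1 only returns 13 whereas C–C bond formation creates the strong C4=O bond and is the one exit. The ortho and para oxygens of ring B allow ionisation at −78 °C, where proton loss from C3 to the chalcone, re-ionisation of 15 at C2–O1 and attack on the geranyl olefins should be slow, and the cold Et3N quench removes the Lewis acid before warming.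

Step 9
Reactants: 15 (2S)-5,7-bis(tert-butyldimethylsilyloxy)-2-[2-(tert-butyldimethylsilyloxy)-5-geranyl-4-methoxyphenyl]chroman-4-one
Product: 16 kuwanon U, (2S)-5,7-dihydroxy-2-(5-geranyl-2-hydroxy-4-methoxyphenyl)chroman-4-one
Conditions: HF·pyridine, excess pyridine, THF, 0 °C to rt (polypropylene); pH 7 buffer
Reagents that add atoms: none
Why: Fluoride cleavage of three aryl silyl ethers in a weakly acidic, pyridine-buffered medium, which avoids the phenoxide-driven retro-oxa-Michael opening to the chalcone (and loss of the C2 configuration) that basic fluoride would cause, and is too dilute in HF to add to the olefins.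

## Compound list

1 | 5-bromo-2-hydroxy-4-methoxybenzaldehyde | COc1cc(O)c(C=O)cc1Br | starting material
2 | 5-bromo-2-(tert-butyldimethylsilyloxy)-4-methoxybenzaldehyde | COc1cc(O[Si](C)(C)C(C)(C)C)c(C=O)cc1Br | intermediate
3 | 5-bromo-2-(tert-butyldimethylsilyloxy)-4-methoxybenzaldehyde dimethyl acetal | COc1cc(O[Si](C)(C)C(C)(C)C)c(C(OC)OC)cc1Br | intermediate
4 | geranyl bromide, (2E)-1-bromo-3,7-dimethylocta-2,6-diene | BrC/C=C(\C)CCC=C(C)C | starting material
5 | 4-(tert-butyldimethylsilyloxy)-5-(dimethoxymethyl)-2-methoxyphenyllithium | COc1cc(O[Si](C)(C)C(C)(C)C)c(C(OC)OC)cc1[Li] | intermediate (not isolated)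
6 | 2-(tert-butyldimethylsilyloxy)-5-geranyl-4-methoxybenzaldehyde dimethyl acetal | COc1cc(O[Si](C)(C)C(C)(C)C)c(C(OC)OC)cc1C/C=C(\C)CCC=C(C)C | intermediate (not isolated)
7 | 2-(tert-butyldimethylsilyloxy)-5-geranyl-4-methoxybenzaldehyde | COc1cc(O[Si](C)(C)C(C)(C)C)c(C=O)cc1C/C=C(\C)CCC=C(C)C | intermediate
8 | 2,4,6-trihydroxybenzoic acid | OC(=O)c1c(O)cc(O)cc1O | starting material
9 | trimethylsilyl 2,4,6-tris(trimethylsilyloxy)benzoate | C[Si](C)(C)OC(=O)c1c(O[Si](C)(C)C)cc(O[Si](C)(C)C)cc1O[Si](C)(C)C | intermediate
10 | rac-2-[2-(tert-butyldimethylsilyloxy)-5-geranyl-4-methoxyphenyl]-5,7-bis(trimethylsilyloxy)-4H-1,3-benzodioxin-4-one | O=C1OC(c2cc(C/C=C(\C)CCC=C(C)C)c(OC)cc2O[Si](C)(C)C(C)(C)C)Oc2cc(O[Si](C)(C)C)cc(O[Si](C)(C)C)c12 | intermediate (not isolated)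
11 | rac-2-[2-(tert-butyldimethylsilyloxy)-5-geranyl-4-methoxyphenyl]-5,7-dihydroxy-4H-1,3-benzodioxin-4-one | O=C1OC(c2cc(C/C=C(\C)CCC=C(C)C)c(OC)cc2O[Si](C)(C)C(C)(C)C)Oc2cc(O)cc(O)c12 | intermediate
12 | rac-5,7-bis(tert-butyldimethylsilyloxy)-2-[2-(tert-butyldimethylsilyloxy)-5-geranyl-4-methoxyphenyl]-4H-1,3-benzodioxin-4-one | O=C1OC(c2cc(C/C=C(\C)CCC=C(C)C)c(OC)cc2O[Si](C)(C)C(C)(C)C)Oc2cc(O[Si](C)(C)C(C)(C)C)cc(O[Si](C)(C)C(C)(C)C)c12 | intermediate
13 | rac-5,7-bis(tert-butyldimethylsilyloxy)-2-[2-(tert-butyldimethylsilyloxy)-5-geranyl-4-methoxyphenyl]-4-methylene-4H-1,3-benzodioxine | C=C1OC(c2cc(C/C=C(\C)CCC=C(C)C)c(OC)cc2O[Si](C)(C)C(C)(C)C)Oc2cc(O[Si](C)(C)C(C)(C)C)cc(O[Si](C)(C)C(C)(C)C)c12 | intermediate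
14 | ring-opened C2=O1+ oxocarbenium ion bearing the ring A trimethylsilyl enol ether (cation of the ion pair; counter-ion is the IDPi anion) | C=C(O[Si](C)(C)C)c1c(O[Si](C)(C)C(C)(C)C)cc(O[Si](C)(C)C(C)(C)C)cc1[O+]=Cc1cc(C/C=C(\C)CCC=C(C)C)c(OC)cc1O[Si](C)(C)C(C)(C)C | intermediate (not isolated)
15 | (2S)-5,7-bis(tert-butyldimethylsilyloxy)-2-[2-(tert-butyldimethylsilyloxy)-5-geranyl-4-methoxyphenyl]chroman-4-one | COc1cc(O[Si](C)(C)C(C)(C)C)c([C@@H]2CC(=O)c3c(O[Si](C)(C)C(C)(C)C)cc(O[Si](C)(C)C(C)(C)C)cc3O2)cc1C/C=C(\C)CCC=C(C)C | intermediate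
16 | kuwanon U, (2S)-5,7-dihydroxy-2-(5-geranyl-2-hydroxy-4-methoxyphenyl)chroman-4-one | COc1cc(O)c([C@@H]2CC(=O)c3c(O)cc(O)cc3O2)cc1C/C=C(\C)CCC=C(C)C | target

## Step count and risks

Total steps: 9. Longest linear sequence: 8 (steps 1, 2, 3, 5, 6, 7, 8, 9 from compound 1). Step 4 is the one-step side branch from 8.

**Step 8 (Proposed new method).**
- Facial selectivity may be poor, because the tris-silylated, geranyl-bearing cation may not sit inside the confined anion.
- Turnover may be slow, because the electron-rich product ketone holds the silylium ion.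
- Raising the temperature to compensate invites proton loss to the chalcone and re-ionisation at C2–O1, which erodes the enantiomeric purity.
- Fallback (known chemistry, sets out from 13, returns at 15): the established racemic Petasis–Ferrier rearrangement with Me2AlCl (CH2Cl2, −78 °C) should give the racemic tris-TBS flavanone F1. Preparative HPLC on a polysaccharide chiral stationary phase then resolves it into 15 and the (2R)-tris-TBS flavanone F2, which is set aside.

**Step 5.**
- The ring B-stabilised C2 cation is passed through twice on the way to the acylal. It may be captured by the geranyl olefins or by the free ring A carbons (Friedel–Crafts alkylation).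
- Adventitious TfOH may cyclise the chain, and the finished acylal may re-ionise.
- Fallback (sets out from 2 and 9, returns at 12): the geranyl chain is introduced only after the dioxinone is built.
  - Condensation of 2 with 9 under the conditions of step 5 leads through the bis-TMS bromo benzodioxinone F3 to the 5,7-dihydroxy bromo benzodioxinone F4. The C5' bromine is inductively withdrawing and meta to C1', so it lowers the tendency to ionise, and no olefin is present.
  - TBSCl/imidazole gives the bis-TBS bromo benzodioxinone F5.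
  - Geranyltributylstannane F6, made from 4 and Bu3SnLi (THF, −78 °C), is joined to F5 in a neutral Stille coupling (Pd(PPh3)4, toluene, 100 °C) to give 12.

**Step 7.**
- The cycloaddition of Cp2Ti=CH2 may be sluggish. The carbonyl is flanked by the peri 5-OTBS group and deactivated by three ring oxygens.
- Prolonged heating would then degrade the acylal, or the enol acetal would be lost during isolation.
- Fallback (sets out from 10, returns at 13): the olefination is run before the bulky silyl groups are installed, and the silyl exchange is moved to the base-stable enol acetal.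
  - 10 is taken from step 5 by a non-aqueous work-up (pyridine, pentane, filtration, evaporation).
  - It is methylenated with Cp2TiMe2 to the bis-TMS enol acetal F7.
  - MeLi (THF, 0 °C) cleaves only the two aryl TMS ethers to give the dilithium 5,7-bis(phenoxide) F8.
  - TBSCl with DMPU traps F8 in the same flask to give 13, so no free phenol ever stands next to the enol ether.

## Further compounds

F1 | step 8 | racemic 5,7-bis(tert-butyldimethylsilyloxy)-2-[2-(tert-butyldimethylsilyloxy)-5-geranyl-4-methoxyphenyl]chroman-4-one | COc1cc(O[Si](C)(C)C(C)(C)C)c(C2CC(=O)c3c(O[Si](C)(C)C(C)(C)C)cc(O[Si](C)(C)C(C)(C)C)cc3O2)cc1C/C=C(\C)CCC=C(C)C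
F2 | step 8 | (2R)-5,7-bis(tert-butyldimethylsilyloxy)-2-[2-(tert-butyldimethylsilyloxy)-5-geranyl-4-methoxyphenyl]chroman-4-one | COc1cc(O[Si](C)(C)C(C)(C)C)c([C@H]2CC(=O)c3c(O[Si](C)(C)C(C)(C)C)cc(O[Si](C)(C)C(C)(C)C)cc3O2)cc1C/C=C(\C)CCC=C(C)C
F3 | step 5 | rac-2-[5-bromo-2-(tert-butyldimethylsilyloxy)-4-methoxyphenyl]-5,7-bis(trimethylsilyloxy)-4H-1,3-benzodioxin-4-one | O=C1OC(c2cc(Br)c(OC)cc2O[Si](C)(C)C(C)(C)C)Oc2cc(O[Si](C)(C)C)cc(O[Si](C)(C)C)c12
F4 | step 5 | rac-2-[5-bromo-2-(tert-butyldimethylsilyloxy)-4-methoxyphenyl]-5,7-dihydroxy-4H-1,3-benzodioxin-4-one | O=C1OC(c2cc(Br)c(OC)cc2O[Si](C)(C)C(C)(C)C)Oc2cc(O)cc(O)c12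
F5 | step 5 | rac-2-[5-bromo-2-(tert-butyldimethylsilyloxy)-4-methoxyphenyl]-5,7-bis(tert-butyldimethylsilyloxy)-4H-1,3-benzodioxin-4-one | O=C1OC(c2cc(Br)c(OC)cc2O[Si](C)(C)C(C)(C)C)Oc2cc(O[Si](C)(C)C(C)(C)C)cc(O[Si](C)(C)C(C)(C)C)c12
F6 | step 5 | geranyltributylstannane | CCCC[Sn](CCCC)(CCCC)C/C=C(\C)CCC=C(C)C
F7 | step 7 | rac-2-[2-(tert-butyldimethylsilyloxy)-5-geranyl-4-methoxyphenyl]-4-methylene-5,7-bis(trimethylsilyloxy)-4H-1,3-benzodioxine | C=C1OC(c2cc(C/C=C(\C)CCC=C(C)C)c(OC)cc2O[Si](C)(C)C(C)(C)C)Oc2cc(O[Si](C)(C)C)cc(O[Si](C)(C)C)c12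
F8 | step 7 | dilithium rac-2-[2-(tert-butyldimethylsilyloxy)-5-geranyl-4-methoxyphenyl]-4-methylene-4H-1,3-benzodioxine-5,7-diolate | C=C1OC(c2cc(C/C=C(\C)CCC=C(C)C)c(OC)cc2O[Si](C)(C)C(C)(C)C)Oc2cc([O-])cc([O-])c12.[Li+].[Li+]
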